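**Plan**

- Retrosynthesis: cut the two C8–C(=O) bonds (acylation), then the two O1–C2 bonds (pyran closure from a tertiary alcohol). In each benzene ring cut C4a–C8a, C5–C6 and C8–C8a (cyclobutenone plus siloxyalkyne benzannulation), then the two bonds from the bridge carbon to a bis-cyclobutenone (two-to-one aldehyde condensation).
- Forward: the 6-methylheptylidene bridge is set first between two four-membered rings, both benzene rings are then built at once around it, the two pyran rings follow, and the acyl groups come last.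
- Enabling feature: each benzene ring carries oxygen on C5, C7 and C8a around the bridge carbon C6, with one CH at C8. The annulation delivers these as silyl ether (C5), benzyl ether (C7) and the only free phenol (C8a), which sits next to the C4a side chain, so the pyran ring can close in one direction only.
- Stereochemistry: the only stereocentres are the two acyl α-carbons, both R, brought in with (R)-2-methylbutanoic acid.

Key step: step 9

Remark: the bridge carbon bears two identical chromanyl groups and is not a stereocentre. Ketene for step 1 is taken from a laboratory ketene generator fed with acetone.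

**Route**

Step 1
Reactants: 1 ethoxyacetylene
Product: 2 3-ethoxycyclobut-2-en-1-one
Conditions: ketene (gas, from acetone in a ketene generator), CH2Cl2, 0 °C
Reagents that add atoms: ketene, C=C=O
Why: Ketene–ynol ether [2+2] cycloaddition in which the nucleophilic CH carbon of the alkyne bonds to the ketene carbonyl carbon, which gives the 3-alkoxycyclobutenone directly.

Step 2
Reactants: 2 3-ethoxycyclobut-2-en-1-one
Product: 3 cyclobutane-1,3-dione
Conditions: 1 M HCl (aq), 0 °C to rt
Reagents that add atoms: water, O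
Why: Acid hydrolysis of a vinylogous ester, which for this enol ether is known to stop cleanly at the crystalline dione when run cold.

Step 3
Reactants: 4 6-methylheptan-1-ol
Product: 5 6-methylheptanal
Conditions: TEMPO (cat.), PhI(OAc)2, CH2Cl2, rt
Reagents that add atoms: none
Why: Oxoammonium-mediated oxidation of a primary alcohol, which stops at the aldehyde under anhydrous conditions.

Step 4
Reactants: 3 cyclobutane-1,3-dione (2.1 equiv); 5 6-methylheptanal
Product: 7 2,2'-(6-methylheptane-1,1-diyl)bis(3-hydroxycyclobut-2-en-1-one), via alkylidene dione 6 (not isolated)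
Conditions: MeCN–H2O (4:1), rt, no added base
Reagents that add atoms: none
Why: Tandem Knoevenagel condensation–Michael addition, the usual two-to-one reaction of cyclic 1,3-diones with aldehydes, here self-catalysed by the strongly acidic enol and driven by the high acceptor strength of alkylidene dione 6.

Step 5
Reactants: 7 2,2'-(6-methylheptane-1,1-diyl)bis(3-hydroxycyclobut-2-en-1-one)
Product: 8 2,2'-(6-methylheptane-1,1-diyl)bis[3-(benzyloxy)cyclobut-2-en-1-one]
Conditions: BnOH (2.4 equiv), PPh3, DIAD, THF, 0 °C to rt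
Reagents that add atoms: benzyl alcohol, OCc1ccccc1
Why: Mitsunobu O-alkylation of an acidic enol; each 2-substituted dione unit is symmetric, so either oxygen gives the same vinylogous ester, and C-alkylation at the fully substituted C2 is disfavoured.

Step 6
Reactants: 9 ethyl pent-4-ynoate
Product: 10 2-methylhex-5-yn-2-ol
Conditions: MeMgBr (3.5 equiv), THF, 0 °C to rt; aq. NH4Cl
Reagents that add atoms: methylmagnesium bromide, C[Mg]Br
Why: Double Grignard addition to an ester gives the tertiary alcohol, with the extra equivalent covering the acidic alkyne C–H.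

Step 7
Reactants: 10 2-methylhex-5-yn-2-ol
Product: 11 triethyl[(2-methylhex-5-yn-2-yl)oxy]silane
Conditions: Et3SiOTf, 2,6-lutidine, CH2Cl2, −78 to 0 °C
Reagents that add atoms: triethylsilyl trifluoromethanesulfonate, CC[Si](CC)(CC)OS(=O)(=O)C(F)(F)F
Why: Silyl triflate silylation is the standard way to protect a hindered tertiary alcohol, and the triethylsilyl ether is chosen because it survives base and heat yet leaves under the mild acid of step 10.

Step 8
Reactants: 11 triethyl[(2-methylhex-5-yn-2-yl)oxy]silane
Product: 14 5-methyl-5-(triethylsilyloxy)-1-(triisopropylsilyloxy)hex-1-yne, via lithium acetylide 12 (not isolated), via lithium ynolate 13 (not isolated)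
Conditions: n-BuLi, THF, −78 °C; LiOOt-Bu (from t-BuOOH and LiN(SiMe3)2), −78 to 0 °C; i-Pr3SiOTf, −78 °C
Reagents that add atoms: tert-butyl hydroperoxide, CC(C)(C)OO; triisopropylsilyl trifluoromethanesulfonate, CC(C)[Si](OS(=O)(=O)C(F)(F)F)(C(C)C)C(C)C
Why: Electrophilic oxygenation of a lithium acetylide by lithium tert-butyl peroxide gives the ynolate, which the bulky silyl triflate traps on oxygen to give a chromatographically stable siloxyalkyne.

Step 9
Reactants: 8 2,2'-(6-methylheptane-1,1-diyl)bis[3-(benzyloxy)cyclobut-2-en-1-one]; 14 5-methyl-5-(triethylsilyloxy)-1-(triisopropylsilyloxy)hex-1-yne (3 equiv)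
Product: 16 4,4'-(6-methylheptane-1,1-diyl)bis[5-(benzyloxy)-2-(3-methyl-3-(triethylsilyloxy)butyl)-3-(triisopropylsilyloxy)phenol], via mono-annulated cyclobutenone 15 (not isolated)
Conditions: degassed toluene, 80 °C then 110 °C, sealed tube
Reagents that add atoms: none
Why: Each 3-benzyloxycyclobutenone opens thermally (4π) to a vinylketene, the alkyne carbon remote from oxygen adds to the ketene carbonyl carbon in a [2+2] cycloaddition, the resulting 4-vinyl-3-siloxycyclobutenone opens again to a dienylketene, and 6π electrocyclisation followed by tautomerisation gives the phenol. The closest known reaction is the Danheiser benzannulation of cyclobutenones with trialkylsiloxyalkynes to resorcinol monosilyl ethers; the donor-substituted (vinylogous ester) cyclobutenone and the twofold run are extensions that should mainly raise the temperature of the first ring opening. Each benzene ring closes by thermal disrotatory six-electron electrocyclisation of the dienylketene (C8–C8a), after C4a–C8a and C5–C6 have been made in the [2+2] step. No stereocentre is formed. The step needs the siloxy carbon to end up next to the bridge-bearing carbon and the ketene oxygen to emerge as the only free phenol, and both follow from the matched polarity of the electrophilic ketene carbon and the nucleophilic alkyne carbon. An excess of 14 keeps the phenol formed in the first annulation from intercepting the second vinylketene as an aryl ester.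

Step 10
Reactants: 16 4,4'-(6-methylheptane-1,1-diyl)bis[5-(benzyloxy)-2-(3-methyl-3-(triethylsilyloxy)butyl)-3-(triisopropylsilyloxy)phenol]
Product: 18 6,6'-(6-methylheptane-1,1-diyl)bis[7-(benzyloxy)-2,2-dimethyl-5-(triisopropylsilyloxy)chromane], via bis(tertiary alcohol) 17 (not isolated)
Conditions: TsOH·H2O (0.2 equiv), toluene, rt to 50 °C
Reagents that add atoms: none
Why: Acid cleaves the labile tertiary triethylsilyl ethers, and the tertiary cations are captured by the only free phenol oxygen (C8a) in an SN1 cycloetherification to the six-membered pyran, while the aryl triisopropylsilyl ether at C5 and the benzyl ether at C7 are inert to catalytic sulfonic acid.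

Step 11
Reactants: 18 6,6'-(6-methylheptane-1,1-diyl)bis[7-(benzyloxy)-2,2-dimethyl-5-(triisopropylsilyloxy)chromane]
Product: 19 6,6'-(6-methylheptane-1,1-diyl)bis[7-(benzyloxy)-2,2-dimethylchroman-5-ol]
Conditions: Bu4NF, AcOH, THF, 0 °C
Reagents that add atoms: none
Why: Fluoride cleaves aryl silyl ethers rapidly, and the acetic acid buffer keeps the electron-rich phenoxides from air oxidation.

Step 12
Reactants: 19 6,6'-(6-methylheptane-1,1-diyl)bis[7-(benzyloxy)-2,2-dimethylchroman-5-ol]
Product: 20 6,6'-(6-methylheptane-1,1-diyl)bis(2,2-dimethylchromane-5,7-diol)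
Conditions: H2 (1 atm), Pd/C (10 wt %), EtOAc, rt
Reagents that add atoms: none
Why: Hydrogenolysis of aryl benzyl ethers over Pd/C is selective here because the molecule holds no other reducible group.

Step 13
Reactants: 21 (R)-2-methylbutanoic acid
Product: 22 (R)-2-methylbutanoyl chloride
Conditions: (COCl)2, DMF (cat.), CH2Cl2, 0 °C to rt
Reagents that add atoms: oxalyl chloride, O=C(Cl)C(=O)Cl
Why: Acid chloride formation through the chloroiminium salt from DMF and oxalyl chloride, run without amine base so that no ketene can form and the α-carbon keeps its R configuration.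

Step 14
Reactants: 20 6,6'-(6-methylheptane-1,1-diyl)bis(2,2-dimethylchromane-5,7-diol); 22 (R)-2-methylbutanoyl chloride (2.4 equiv)
Product: 23 6,6'-(6-methylheptane-1,1-diyl)bis{5,7-dihydroxy-2,2-dimethyl-8-[(2R)-2-methylbutanoyl]chromane}
Conditions: AlCl3 (6 equiv), PhNO2–CH2Cl2, 0 °C to rt; cold 1 M HCl
Reagents that add atoms: none
Why: Friedel–Crafts C-acylation of a phloroglucinol-type ring at its only unsubstituted carbon C8 (any aryl ester formed first should rearrange in a Fries sense), with both R stereocentres carried over unchanged from 22 because the reaction is run cold and without base.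

**Compound list**

1 | ethoxyacetylene | C#COCC | starting material
2 | 3-ethoxycyclobut-2-en-1-one | CCOC1=CC(=O)C1 | intermediate
3 | cyclobutane-1,3-dione | O=C1CC(=O)C1 | intermediate
4 | 6-methylheptan-1-ol | CC(C)CCCCCO | starting material
5 | 6-methylheptanal | CC(C)CCCCC=O | intermediate
6 | 2-(6-methylheptylidene)cyclobutane-1,3-dione (not isolated) | CC(C)CCCCC=C1C(=O)CC1=O | intermediate
7 | 2,2'-(6-methylheptane-1,1-diyl)bis(3-hydroxycyclobut-2-en-1-one) | CC(C)CCCCC(C1=C(O)CC1=O)C1=C(O)CC1=O | intermediate
8 | 2,2'-(6-methylheptane-1,1-diyl)bis[3-(benzyloxy)cyclobut-2-en-1-one] | CC(C)CCCCC(C1=C(OCc2ccccc2)CC1=O)C1=C(OCc2ccccc2)CC1=O | intermediate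
9 | ethyl pent-4-ynoate | C#CCCC(=O)OCC | starting material
10 | 2-methylhex-5-yn-2-ol | C#CCCC(C)(C)O | intermediate
11 | triethyl[(2-methylhex-5-yn-2-yl)oxy]silane | C#CCCC(C)(C)O[Si](CC)(CC)CC | intermediate
12 | lithium acetylide of 11 (not isolated) | [Li]C#CCCC(C)(C)O[Si](CC)(CC)CC | intermediate
13 | lithium 5-methyl-5-(triethylsilyloxy)hex-1-yn-1-olate (not isolated) | [Li+].[O-]C#CCCC(C)(C)O[Si](CC)(CC)CC | intermediate
14 | 5-methyl-5-(triethylsilyloxy)-1-(triisopropylsilyloxy)hex-1-yne | CC(C)[Si](OC#CCCC(C)(C)O[Si](CC)(CC)CC)(C(C)C)C(C)C | intermediate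
15 | mono-annulated cyclobutenone: 3-(benzyloxy)-2-{1-[6-(benzyloxy)-4-hydroxy-3-(3-methyl-3-(triethylsilyloxy)butyl)-2-(triisopropylsilyloxy)phenyl]-6-methylheptyl}cyclobut-2-en-1-one (not isolated) | CC(C)CCCCC(C1=C(OCc2ccccc2)CC1=O)c1c(OCc2ccccc2)cc(O)c(CCC(C)(C)O[Si](CC)(CC)CC)c1O[Si](C(C)C)(C(C)C)C(C)C | intermediate
16 | 4,4'-(6-methylheptane-1,1-diyl)bis[5-(benzyloxy)-2-(3-methyl-3-(triethylsilyloxy)butyl)-3-(triisopropylsilyloxy)phenol] | CC(C)CCCCC(c1c(OCc2ccccc2)cc(O)c(CCC(C)(C)O[Si](CC)(CC)CC)c1O[Si](C(C)C)(C(C)C)C(C)C)c1c(OCc2ccccc2)cc(O)c(CCC(C)(C)O[Si](CC)(CC)CC)c1O[Si](C(C)C)(C(C)C)C(C)C | intermediate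
17 | 4,4'-(6-methylheptane-1,1-diyl)bis[5-(benzyloxy)-2-(3-hydroxy-3-methylbutyl)-3-(triisopropylsilyloxy)phenol] (not isolated) | CC(C)CCCCC(c1c(OCc2ccccc2)cc(O)c(CCC(C)(C)O)c1O[Si](C(C)C)(C(C)C)C(C)C)c1c(OCc2ccccc2)cc(O)c(CCC(C)(C)O)c1O[Si](C(C)C)(C(C)C)C(C)C | intermediate
18 | 6,6'-(6-methylheptane-1,1-diyl)bis[7-(benzyloxy)-2,2-dimethyl-5-(triisopropylsilyloxy)chromane] | CC(C)CCCCC(c1c(OCc2ccccc2)cc2OC(C)(C)CCc2c1O[Si](C(C)C)(C(C)C)C(C)C)c1c(OCc2ccccc2)cc2OC(C)(C)CCc2c1O[Si](C(C)C)(C(C)C)C(C)C | intermediate
19 | 6,6'-(6-methylheptane-1,1-diyl)bis[7-(benzyloxy)-2,2-dimethylchroman-5-ol] | CC(C)CCCCC(c1c(OCc2ccccc2)cc2OC(C)(C)CCc2c1O)c1c(OCc2ccccc2)cc2OC(C)(C)CCc2c1O | intermediate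
20 | 6,6'-(6-methylheptane-1,1-diyl)bis(2,2-dimethylchromane-5,7-diol) | CC(C)CCCCC(c1c(O)cc2OC(C)(C)CCc2c1O)c1c(O)cc2OC(C)(C)CCc2c1O | intermediate
21 | (R)-2-methylbutanoic acid | CC[C@@H](C)C(=O)O | starting material
22 | (R)-2-methylbutanoyl chloride | CC[C@@H](C)C(=O)Cl | intermediate
23 | 6,6'-(6-methylheptane-1,1-diyl)bis{5,7-dihydroxy-2,2-dimethyl-8-[(2R)-2-methylbutanoyl]chromane} | CC[C@@H](C)C(=O)c1c(O)c(C(CCCCC(C)C)c2c(O)c3c(c(C(=O)[C@H](C)CC)c2O)OC(C)(C)CC3)c(O)c2c1OC(C)(C)CC2 | target

**Count**

Total steps: 14. Longest linear sequence: 9 steps (steps 1, 2, 4, 5, 9, 10, 11, 12, 14).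

**Steps most likely to fail**

Step 9. The vinylogous ester character of the 3-benzyloxycyclobutenone may slow the first ring opening to temperatures at which the siloxyalkyne begins to rearrange by silyl shift. The crowded bridge carbon may stall the sequence after one annulation, and the first-formed phenol may trap the second vinylketene. The fallback gives up the de novo ring construction and sets out from 5 and 22. Phloroglucinol would be C-acylated with 22 (AlCl3, PhNO2) to (R)-2-methyl-1-(2,4,6-trihydroxyphenyl)butan-1-one F1. This would be C-prenylated with prenyl bromide in aqueous KOH to (R)-2-methyl-1-[2,4,6-trihydroxy-3-(3-methylbut-2-en-1-yl)phenyl]butan-1-one F2. Acid would close the pyran onto the hydroxyl next to the acyl group to give (R)-1-(5,7-dihydroxy-2,2-dimethylchroman-8-yl)-2-methylbutan-1-one F3, which would have to be separated from its 6-acyl isomer. Two equivalents of F3 would then be condensed with 5 at the only free ring carbon C6, by the aldehyde coupling through an ortho-quinone methide that is established for bridged acylphloroglucinol dimers. The route is rejoined at 23.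

Step 4. The strained dione may be cleaved at a carbonyl group by water before it condenses, or alkylidene dione 6 may oligomerise faster than the second dione adds. The fallback replaces the free dione by a stable vinylogous amide and sets out from 2 and 5. Addition–elimination of pyrrolidine on 2 would give 3-(pyrrolidin-1-yl)cyclobut-2-en-1-one F4, whose C2 is a robust enaminone nucleophile. Two equivalents of F4 would condense with 5 in AcOH to 2,2'-(6-methylheptane-1,1-diyl)bis[3-(pyrrolidin-1-yl)cyclobut-2-en-1-one] F5. Hydrolysis of both enaminones with cold aqueous HCl would return the route at 7.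

Step 14. The strong Lewis acid may cleave the electron-rich diarylmethine bridge in a retro-Friedel–Crafts sense, may open a pyran ring and let it reclose onto the C5 oxygen, and may erode the configuration α to the new ketone. The fallback introduces the acyl groups by an organometallic route before deprotection and sets out from 18 and 22. Bromination of 18 with N-bromosuccinimide at the only free ring carbon would give the 8,8'-dibromide F6. Separately, 22 and N,O-dimethylhydroxylamine would give (R)-N-methoxy-N,2-dimethylbutanamide F7. Bromine–lithium exchange on F6 (t-BuLi, THF, −78 °C) and addition of F7 would give the protected bis-ketone F8. Buffered Bu4NF would then give the 5,5'-diol F9, and hydrogenolysis over Pd/C would rejoin the route at 23.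

**Further compounds**

F1 | step 9 | (R)-2-methyl-1-(2,4,6-trihydroxyphenyl)butan-1-one | CC[C@@H](C)C(=O)c1c(O)cc(O)cc1O
F2 | step 9 | (R)-2-methyl-1-[2,4,6-trihydroxy-3-(3-methylbut-2-en-1-yl)phenyl]butan-1-one | CC[C@@H](C)C(=O)c1c(O)cc(O)c(CC=C(C)C)c1O
F3 | step 9 | (R)-1-(5,7-dihydroxy-2,2-dimethylchroman-8-yl)-2-methylbutan-1-one | CC[C@@H](C)C(=O)c1c(O)cc(O)c2CCC(C)(C)Oc12
F4 | step 4 | 3-(pyrrolidin-1-yl)cyclobut-2-en-1-one | O=C1CC(N2CCCC2)=C1
F5 | step 4 | 2,2'-(6-methylheptane-1,1-diyl)bis[3-(pyrrolidin-1-yl)cyclobut-2-en-1-one] | CC(C)CCCCC(C1=C(N2CCCC2)CC1=O)C1=C(N2CCCC2)CC1=O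
F6 | step 14 | 6,6'-(6-methylheptane-1,1-diyl)bis[7-(benzyloxy)-8-bromo-2,2-dimethyl-5-(triisopropylsilyloxy)chromane] | CC(C)CCCCC(c1c(OCc2ccccc2)c(Br)c2OC(C)(C)CCc2c1O[Si](C(C)C)(C(C)C)C(C)C)c1c(OCc2ccccc2)c(Br)c2OC(C)(C)CCc2c1O[Si](C(C)C)(C(C)C)C(C)C
F7 | step 14 | (R)-N-methoxy-N,2-dimethylbutanamide | CC[C@@H](C)C(=O)N(C)OC
F8 | step 14 | 6,6'-(6-methylheptane-1,1-diyl)bis{7-(benzyloxy)-2,2-dimethyl-8-[(2R)-2-methylbutanoyl]-5-(triisopropylsilyloxy)chromane} | CC(C)CCCCC(c1c(OCc2ccccc2)c(C(=O)[C@H](C)CC)c2OC(C)(C)CCc2c1O[Si](C(C)C)(C(C)C)C(C)C)c1c(OCc2ccccc2)c(C(=O)[C@H](C)CC)c2OC(C)(C)CCc2c1O[Si](C(C)C)(C(C)C)C(C)C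
F9 | step 14 | 6,6'-(6-methylheptane-1,1-diyl)bis{7-(benzyloxy)-5-hydroxy-2,2-dimethyl-8-[(2R)-2-methylbutanoyl]chromane} | CC(C)CCCCC(c1c(OCc2ccccc2)c(C(=O)[C@H](C)CC)c2OC(C)(C)CCc2c1O)c1c(OCc2ccccc2)c(C(=O)[C@H](C)CC)c2OC(C)(C)CCc2c1O
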